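Late in the dawn run, at 30.0 h, target reads 33.6% and starting material 66.3%. Together they make 99.9%, so target accounts for the starting material lost, within the scatter.

| flask | starting material | second substrate | free catalyst | remark |
|---|---|---|---|---|
| dusk | 27 mM | 13.5 mM | 84 µM | the very flask that is asked about, followed so far |
| dawn | 27 mM | 13.5 mM | 130 µM | run made earlier |
| flask | 27 mM | 13.5 mM | 84 µM |  |

- dusk (time / h: target / %, starting material / %): 1.33: 1.2, 99.2; 2.50: 3.1, 96.5; 4.00: 4.3, 95.7; 5.00: 5.2, 95.9; 6.00: 5.8, 93.6
- dawn (time / h: target / %, starting material / %): 2.50: 3.7, 95.1; 5.00: 7.6, 93.1; 8.00: 11.4, 87.2; 15.0: 20.4, 78.9; 30.0: 33.6, 66.3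

(standard deviation of a reading: 0.5 percentage points)

* apparent order in second substrate when 50% of the starting material are converted (percent change of the rate of making target for one percent more second substrate charged)
* factor on the rate of making target when 50% of the starting material are converted if second substrate is charged twice over

- the numbers in the tables scatter with a standard deviation of 0.5 percentage points
- no earlier run changes the charge of second substrate; that part of a forecast is a guess

I run the dusk flask forward from its first hours. By 6.00 h it has made 5.8% target, an opening pace of 0.261 mM h⁻¹. Which step is fast, I can't read from these runs. At 5.00 h the dusk target over the dawn target is 0.684, and the catalyst ratio is 0.646, so I scale time by catalyst.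

For the middle of the run, target over starting material left grows about in step with time in the dawn run. I take that line from its last reading. Scaled by catalyst, the dusk flask reaches 50% at 91.8 h. I call this the half-time, the time to that conversion.

At the end second substrate comes into question, and no reading shows it. The line I took from the dawn run carries no term for second substrate. So I guess that making target doesn't draw on it, with an order near zero and a factor near one. No run varies that charge, so this stays a guess.

The forecast differs. It gives an order of 1.8 and a factor of 2.7. Its ground is a rate proportional to catalyst, starting material and second substrate, with a charge of “two starting material per second substrate”.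

The dusk flask gives an order of 4.1 × 10⁻⁴ and a factor of 1.00.

    starting material + free catalyst ⇌ catalyst intermediate A (K = 14.0 L mol⁻¹, k = 14.1 L mol⁻¹ min⁻¹)
    catalyst intermediate A → free catalyst + target (k = 0.272 min⁻¹)
    second substrate + free catalyst ⇌ catalyst intermediate B (K = 79.0 L mol⁻¹, k = 18.0 L mol⁻¹ min⁻¹)
    catalyst intermediate B → free catalyst + second product (k = 5.84 min⁻¹)
    free catalyst ⇌ dormant form (K = 5.70, k = 5.23 × 10⁻⁴ min⁻¹)
    free catalyst → spent catalyst (k = 2.01 × 10⁻⁶ min⁻¹)

In the scheme, second substrate goes through catalyst intermediate B to second product, and target comes from catalyst intermediate A by a step without second substrate. In the dusk flask, the half-life of second substrate by its forward step into catalyst intermediate B alone is 12 h at 8.07 h, shorter than my half-time of 91.8 h, which holds 7.65 of them, and half conversion comes later still, at 169 h. In that flask second substrate stands at 22.8% of its charge at 30.0 h and at 0.339% at 300 h, when starting material is still 37.4%.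

Readings and results were computed for substances that don't exist; scatter was added.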